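Slowness is what you see first in the earlier runs: the target stays within the scatter at first and then picks up, and the question is what that costs Tuesday's, which sits at −25 °C for 12 h before it warms.

in all of them: precatalyst 16 mM
- midnight: starting material 0.80 M; reagent 1.7 M; temperature −18 °C; run made earlier
- noon: starting material 0.80 M; reagent 2.6 M; temperature −1 °C; run made earlier
- spring: starting material 1.6 M; reagent 1.2 M; temperature −18 °C; run made earlier
- Sunday's: starting material 0.80 M; reagent 1.20 M; temperature −25 °C; time 40 h
- Saturday's: starting material 0.80 M; reagent 1.20 M; temperature 5 °C; time 40 h
- Thursday's: starting material 0.80 M; reagent 1.20 M; temperature −10 °C; time 40 h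
- Tuesday's: starting material 0.80 M; reagent 1.20 M; at −25 °C until 12 h, from then on at 5 °C; time 40 h

| run | time / h | target / % |
|---|---|---|
| midnight | 3.00 | 0.4 |
| midnight | 8.00 | 0.2 |
| midnight | 15.0 | 1.7 |
| midnight | 25.0 | 3.8 |
| noon | 0.667 | 1.2 |
| noon | 1.33 | 0.7 |
| noon | 3.00 | 3.4 |
| noon | 8.00 | 19.3 |
| spring | 6.00 | 0.7 |
| spring | 12.0 | 0.3 |
| spring | 20.0 | 0.3 |
| spring | 25.0 | 3.2 |

(each reading ± 1 percentage point)

- what was read earlier has a scatter of 1 percentage point, one standard deviation

1. the flask with the highest amount of target, in percent of the starting material charged ("all alike" if they lie within 1.5 percentage points) (Sunday's / Saturday's / Thursday's / Tuesday's / all alike)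
2. final target, as a percentage of the starting material charged, in Sunday's
3. final target, as a percentage of the starting material charged, in Saturday's
4. final target, as a percentage of the starting material charged, in Thursday's
5. final target, as a percentage of the starting material charged, in Tuesday's

Turn the question round: Tuesday's can end level with Saturday's, within 1.5 percentage points, if both flasks finish, and for that its 28.0 h of warmth must be enough to use up the charge. To test that, replace each curve by its mean. From the noon run, 19.3% after 8.00 h, you get 41.5 h as the hours a flask would need to turn its charge into target at its mean rate so far, the time read divided by the share made, the filling time. The error of the mean is known in kind: on a curve growing as the square of time the rate at the last reading is twice the mean, so this figure errs on the slow side early, while a shrinking charge later errs the other way.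

The midnight run reads 658 h, so carrying the same step per degree on to 5 °C gives me 15.6 h. That step also contains a difference in the hour read, which I leave in, and a difference in reagent, and assuming proportion from c(reagent) = 2.6 M down to 1.20 M gives 33.9 h. This is my own reckoning, and it is shorter than Saturday's 40 h but longer than Tuesday's warm hours, by a factor of 1.21. So I expect Saturday's ahead and Tuesday's short of the finish.

The forecast also names Saturday's, with 1.3% for Sunday's, 90% for Saturday's, 18% for Thursday's and 88% for Tuesday's, a flask at 5 °C being “essentially complete in 15 h”; there it differs from my reckoning, since it has Tuesday's finishing.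

The flasks give Saturday's as the highest: 1.36% in Sunday's, 75.8% in Saturday's, 32.8% in Thursday's and 71.2% in Tuesday's.

    starting material + free catalyst → catalyst intermediate A (k = 0.270 M⁻¹ min⁻¹, Ea = 53.0 kJ mol⁻¹)
    reagent + catalyst intermediate A ⇌ catalyst intermediate B (K = 0.760 M⁻¹, k = 1.80 M⁻¹ min⁻¹, Ea = 43.0 kJ mol⁻¹, ΔH = −15.0 kJ mol⁻¹)
    catalyst intermediate B → free catalyst + target (k = 0.150 min⁻¹, Ea = 73.0 kJ mol⁻¹)
    precatalyst → free catalyst (k = 0.0110 min⁻¹, Ea = 82.0 kJ mol⁻¹)
    free catalyst → spent catalyst (k = 0.00170 min⁻¹, Ea = 98.0 kJ mol⁻¹)
    starting material + target → side product (k = 2.80 × 10⁻⁴ M⁻¹ min⁻¹, Ea = 63.0 kJ mol⁻¹)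
    (constants at 5 °C)

Counting its warm hours, Tuesday's has a filling time of 39.3 h, longer than those hours. Saturday's, over its full run, shows 52.8 h, a longer figure than Tuesday's, though Saturday's was warm throughout. The mean hides a falling rate: Saturday's reached half conversion by 11.7 h and ended with 83.2% of its catalyst spent, and the conversion of free catalyst into spent catalyst is the main reason for its shortfall. With that step taken away, Saturday's reaches 89.5%, a filling time of 44.7 h.

(The runs are simulated with made-up constants, and the scatter is random.)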